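## Retrosynthetic overview
1. Jaspaquinol ⇒ (retro [1,3] O-to-C allyl shift) its isomer, the hydroquinone mono-ether of the C20 allylic alcohol. All four free positions of hydroquinone are equivalent, so only one C-allyl product can arise.
2. Key disconnection: the ArO–CH2 carbon–oxygen bond of that ether ⇒ hydroquinone + the (2E,6E)-C20 allylic alcohol. This C–O bond is the only union of the aromatic and terpenoid halves and needs no protecting group.
3. C20 alcohol ⇒ C5(sp3)–C6(sp2) bond by B-alkyl Suzuki–Miyaura coupling: C14 (E)-vinyl iodide + C6 (E)-dienol.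
4. Vinyl iodide ⇒ terminal alkyne (syn-carboalumination sets the 6E alkene) ⇒ dihydro-β-ionone. Dienol ⇒ (E)-3-methylpent-2-en-4-yn-1-ol (the 2E alkene is bought).
5. No ring is formed: the cyclohexene ring comes in with dihydro-β-ionone and the arene with hydroquinone.

Assumption: jaspaquinol has no stereocentre, so "single enantiomer" is read as the single (2E,6E) geometric isomer drawn.

## Route

Step 1
Reactants: 1 dihydro-β-ionone (4-(2,6,6-trimethylcyclohex-1-en-1-yl)butan-2-one)
Product: 3 2-(but-3-yn-1-yl)-1,3,3-trimethylcyclohex-1-ene, via enol phosphate 2 (not isolated)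
Conditions: LiN(iPr)2 (1.1 equiv), THF, −78 °C; ClP(O)(OEt)2, −78 °C → rt; LiN(iPr)2 (2.3 equiv), −78 °C → rt; H2O
Reagents that add atoms: none
Why: Kinetic deprotonation at the CH3 group, O-phosphorylation and base-induced elimination of the phosphate (Negishi methyl ketone to terminal alkyne protocol) leave the tetrasubstituted ring alkene untouched, and no stereocentre is formed.

Step 2
Reactants: 3 2-(but-3-yn-1-yl)-1,3,3-trimethylcyclohex-1-ene
Product: 5 2-[(3E)-4-iodo-3-methylbut-3-en-1-yl]-1,3,3-trimethylcyclohex-1-ene, via alkenylalane 4 (not isolated)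
Conditions: Me3Al (2.0 equiv), Cp2ZrCl2 (0.25 equiv), CH2Cl2, 0 °C → rt; I2, THF, −30 → 0 °C
Reagents that add atoms: trimethylaluminium C[Al](C)C; iodine II
Why: Zirconium-catalysed syn-carboalumination (Negishi) puts CH3 on the internal and Al on the terminal alkyne carbon from the same face, and iodinolysis with retention fixes the first E-trisubstituted alkene (>98:2) while the hindered ring alkene is inert.

Step 3
Reactants: 6 (2E)-3-methylpent-2-en-4-yn-1-ol
Product: 7 (2E)-3-methylpenta-2,4-dien-1-ol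
Conditions: H2 (1 atm, stopped at 1.0 equiv), 5% Pd/CaCO3 poisoned with Pb(OAc)2, quinoline, Et2O, 0 °C
Reagents that add atoms: none
Why: Lindlar semi-hydrogenation stops at the vinyl stage because the poisoned palladium surface binds the terminal alkyne much more strongly than the diene, and the existing E alkene is not touched.

Step 4
Reactants: 7 (2E)-3-methylpenta-2,4-dien-1-ol; 5 2-[(3E)-4-iodo-3-methylbut-3-en-1-yl]-1,3,3-trimethylcyclohex-1-ene
Product: 9 (2E,6E)-3,7-dimethyl-9-(2,6,6-trimethylcyclohex-1-en-1-yl)nona-2,6-dien-1-ol, via bis-boryl adduct 8 (not isolated)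
Conditions: 7, 9-BBN-H (2.2 equiv), THF, 0 °C → rt; then 3 M aq NaOH, 5, Pd(dppf)Cl2 (5 mol %), THF, rt
Reagents that add atoms: none
Why: The first 9-BBN-H caps the OH as a borinate and the second adds anti-Markovnikov to the only monosubstituted alkene (the trisubstituted one reacts far more slowly), after which the B-alkyl Suzuki–Miyaura coupling joins the primary alkylborane to the vinyl iodide with retention, so both E alkenes are carried through.

Step 5
Reactants: 9 (2E,6E)-3,7-dimethyl-9-(2,6,6-trimethylcyclohex-1-en-1-yl)nona-2,6-dien-1-ol; 10 hydroquinone (benzene-1,4-diol)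
Product: 11 4-{[(2E,6E)-3,7-dimethyl-9-(2,6,6-trimethylcyclohex-1-en-1-yl)nona-2,6-dien-1-yl]oxy}phenol
Conditions: PPh3 (1.3 equiv) + DIAD (1.3 equiv) premixed, THF, 0 °C; then 10 (5 equiv) and 9, 0 °C → rt; excess 10 washed out with water
Reagents that add atoms: none
Why: Mitsunobu etherification, in which the activated primary allylic carbon is displaced in SN2 fashion by the phenol oxygen (pKa about 10) without allylic transposition or E/Z change, and the five-fold excess of water-soluble 10 holds the reaction at the mono-ether.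

Step 6
Reactants: 11 4-{[(2E,6E)-3,7-dimethyl-9-(2,6,6-trimethylcyclohex-1-en-1-yl)nona-2,6-dien-1-yl]oxy}phenol
Product: 13 jaspaquinol (2-[(2E,6E)-3,7-dimethyl-9-(2,6,6-trimethylcyclohex-1-en-1-yl)nona-2,6-dien-1-yl]benzene-1,4-diol), via ortho-dienone 12 (not isolated)
Conditions: Li[Al(OC(CF3)3)4] (5 mol %), 2,6-di-tert-butyl-4-methylpyridine (10 mol %), CH2Cl2 (0.02 M), Ar, −20 °C → rt
Reagents that add atoms: none
Why: Proposed new method: a lithium cation left almost unsolvated by the weakly coordinating [Al(OC(CF3)3)4]− anion binds the ether oxygen of 11 and heterolyses the allylic C–O bond to a tight pair of lithium 4-hydroxyphenoxide and the 3,3-dialkylallyl cation, which in dilute low-polarity CH2Cl2 collapses in the solvent cage through its unhindered CH2 terminus onto a ring carbon faster than the cation can rotate (E retained) or meet the remote alkenes; O-return only regenerates 11, C-attack gives 12 whose tautomerisation makes the step irreversible, every ring position leads to the same 13, and the hindered pyridine (too bulky to bind Li+) removes stray protons so that chroman closure and polyene cyclisation, the usual failures with BF3·OEt2 or protic acids, have no catalyst; the closest known reaction types are the [1,3] O-to-C shift of allyl vinyl ethers in concentrated LiClO4/Et2O and the MgSiO3-promoted [1,3] shift of allyl aryl ethers, neither shown with a catalytic weakly coordinated lithium salt or on an unprotected hydroquinone mono-ether of a 1,5-polyene.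

## Compound list
1 | dihydro-β-ionone, 4-(2,6,6-trimethylcyclohex-1-en-1-yl)butan-2-one | CC1=C(CCC(C)=O)C(C)(C)CCC1 | starting material
2 | diethyl 4-(2,6,6-trimethylcyclohex-1-en-1-yl)but-1-en-2-yl phosphate (enol phosphate) | CC1=C(CCC(=C)OP(=O)(OCC)OCC)C(C)(C)CCC1 | intermediate
3 | 2-(but-3-yn-1-yl)-1,3,3-trimethylcyclohex-1-ene | CC1=C(CCC#C)C(C)(C)CCC1 | intermediate
4 | dimethyl[(1E)-2-methyl-4-(2,6,6-trimethylcyclohex-1-en-1-yl)but-1-en-1-yl]alane (alkenylalane) | CC1=C(CC/C(C)=C/[Al](C)C)C(C)(C)CCC1 | intermediate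
5 | 2-[(3E)-4-iodo-3-methylbut-3-en-1-yl]-1,3,3-trimethylcyclohex-1-ene | CC1=C(CC/C(C)=C/I)C(C)(C)CCC1 | intermediate
6 | (2E)-3-methylpent-2-en-4-yn-1-ol | C#C/C(C)=C/CO | starting material
7 | (2E)-3-methylpenta-2,4-dien-1-ol | C=C/C(C)=C/CO | intermediate
8 | 9-[(3E)-5-(9-borabicyclo[3.3.1]nonan-9-yloxy)-3-methylpent-3-en-1-yl]-9-borabicyclo[3.3.1]nonane (bis-boryl adduct) | C(C/C(C)=C/COB1C2CCCC1CCC2)B3C4CCCC3CCC4 | intermediate
9 | (2E,6E)-3,7-dimethyl-9-(2,6,6-trimethylcyclohex-1-en-1-yl)nona-2,6-dien-1-ol | CC1=C(CC/C(C)=C/CC/C(C)=C/CO)C(C)(C)CCC1 | intermediate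
10 | hydroquinone, benzene-1,4-diol | Oc1ccc(O)cc1 | starting material
11 | 4-{[(2E,6E)-3,7-dimethyl-9-(2,6,6-trimethylcyclohex-1-en-1-yl)nona-2,6-dien-1-yl]oxy}phenol | CC1=C(CC/C(C)=C/CC/C(C)=C/COc2ccc(O)cc2)C(C)(C)CCC1 | intermediate
12 | 6-[(2E,6E)-3,7-dimethyl-9-(2,6,6-trimethylcyclohex-1-en-1-yl)nona-2,6-dien-1-yl]-4-hydroxycyclohexa-2,4-dien-1-one (ortho-dienone; racemic sp3 centre, lost on tautomerisation) | CC1=C(CC/C(C)=C/CC/C(C)=C/CC2C=C(O)C=CC2=O)C(C)(C)CCC1 | intermediate
13 | jaspaquinol, 2-[(2E,6E)-3,7-dimethyl-9-(2,6,6-trimethylcyclohex-1-en-1-yl)nona-2,6-dien-1-yl]benzene-1,4-diol | CC1=C(CC/C(C)=C/CC/C(C)=C/Cc2cc(O)ccc2O)C(C)(C)CCC1 | target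

## Step count and risks
Total steps: 6. Longest linear sequence: 5 (1 → 3 → 5 → 9 → 11 → 13).

**Step 6 (the proposed new step).**
- Risk: the lithium salt may be too weak to ionise 11.
- Risk: the ion pair may leave the cage, which gives crossover products (bis-allylated material plus hydroquinone) or some chroman.
- Fallback (known chemistry), from 9 back to 13, making the aryl–carbon bond directly. PBr3 in Et2O at −10 °C turns 9 into the C20 allylic bromide F1.
- 1,4-Dimethoxybenzene is ortho-lithiated with n-BuLi/TMEDA to 2,5-dimethoxyphenyllithium F2. In the presence of CuI, F2 is alkylated by F1 at the primary carbon to give the polyprenyl dimethoxybenzene F3.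
- (NH4)2Ce(NO3)6 in MeCN/H2O at 0 °C gives the benzoquinone F4. Shaking F4 with aqueous Na2S2O4 in Et2O delivers 13.

**Step 4.**
- Risk: the volatile dienol 7 may polymerise or be hydroborated twice.
- Risk: the O-borinate may slow transmetalation, so that 5 is mainly reduced.
- Fallback, from 5 back to 9, which builds the second E alkene by carbometalation and needs no 6, 7 or 8. Commercial (4-bromobut-1-yn-1-yl)trimethylsilane and Zn dust/LiCl give the homopropargyl zinc bromide F5.
- Negishi coupling of F5 with 5 under Pd(PPh3)4 in THF gives the silyl enyne F6. K2CO3/MeOH gives the terminal enyne F7.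
- A second Me3Al/Cp2ZrCl2 carboalumination of F7, followed by n-BuLi and (CH2O)n, gives 9.

**Step 5.**
- Risk: DIAD may oxidise hydroquinone to benzoquinone.
- Risk: bis-ether or some transposed tertiary ether may form.
- Fallback, from 9 back to 11, by halide displacement with a mono-protected hydroquinone. NCS/Me2S in CH2Cl2 (−30 → 0 °C) converts 9 into the C20 allylic chloride F8.
- Commercial 4-hydroxyphenyl benzoate with K2CO3 in DMF at rt is O-alkylated by F8 to the ether benzoate F9. K2CO3/MeOH removes the benzoate to give 11.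

## Further compounds
F1 | step 6 | 2-[(3E,7E)-9-bromo-3,7-dimethylnona-3,7-dien-1-yl]-1,3,3-trimethylcyclohex-1-ene | CC1=C(CC/C(C)=C/CC/C(C)=C/CBr)C(C)(C)CCC1
F2 | step 6 | 2,5-dimethoxyphenyllithium | [Li]c1cc(OC)ccc1OC
F3 | step 6 | 2-[(2E,6E)-3,7-dimethyl-9-(2,6,6-trimethylcyclohex-1-en-1-yl)nona-2,6-dien-1-yl]-1,4-dimethoxybenzene | CC1=C(CC/C(C)=C/CC/C(C)=C/Cc2cc(OC)ccc2OC)C(C)(C)CCC1
F4 | step 6 | 2-[(2E,6E)-3,7-dimethyl-9-(2,6,6-trimethylcyclohex-1-en-1-yl)nona-2,6-dien-1-yl]cyclohexa-2,5-diene-1,4-dione | CC1=C(CC/C(C)=C/CC/C(C)=C/CC2=CC(=O)C=CC2=O)C(C)(C)CCC1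
F5 | step 4 | [4-(trimethylsilyl)but-3-yn-1-yl]zinc bromide | C[Si](C)(C)C#CCC[Zn]Br
F6 | step 4 | trimethyl[(5E)-6-methyl-8-(2,6,6-trimethylcyclohex-1-en-1-yl)oct-5-en-1-yn-1-yl]silane | CC1=C(CC/C(C)=C/CCC#C[Si](C)(C)C)C(C)(C)CCC1
F7 | step 4 | 1,3,3-trimethyl-2-[(3E)-3-methyloct-3-en-7-yn-1-yl]cyclohex-1-ene | CC1=C(CC/C(C)=C/CCC#C)C(C)(C)CCC1
F8 | step 5 | 2-[(3E,7E)-9-chloro-3,7-dimethylnona-3,7-dien-1-yl]-1,3,3-trimethylcyclohex-1-ene | CC1=C(CC/C(C)=C/CC/C(C)=C/CCl)C(C)(C)CCC1
F9 | step 5 | 4-{[(2E,6E)-3,7-dimethyl-9-(2,6,6-trimethylcyclohex-1-en-1-yl)nona-2,6-dien-1-yl]oxy}phenyl benzoate | CC1=C(CC/C(C)=C/CC/C(C)=C/COc2ccc(OC(=O)c3ccccc3)cc2)C(C)(C)CCC1
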